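## Retrosynthetic overview

1. The last skeletal bond is C4(upper)–C6'(lower), made by Friedel–Crafts attack of the lower flavan on the C4 cation of a 2,3-cis, 3-O-acetylated upper unit (this gives 4β). The acetate is then removed, the upper C3 carbinol is inverted by oxidation and hydride reduction, and seven benzyl ethers are cleaved.
2. Both flavan units come from one racemic flavan-3-one 20 by two dynamic kinetic transfer hydrogenations with antipodal catalysts. This works because C2–H lies between the C3 carbonyl, O1 and ring B and is therefore epimerisable.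
3. Ring C (O1–C2–C3–C4–C4a–C8a) is made in one operation from aryne 15 and α-ethoxycinnamaldehyde 5. A (2+2) addition gives a four-membered 2H-benzoxete (O1, C4, C4a, C8a), which expands by the two carbons C3 and C2 through an o-quinone methide and oxa-6π closure to a 3-ethoxy-2H-chromene, the masked flavan-3-one.
4. Enabling feature: in ring A, O1 and C4 sit on the adjacent carbons C8a and C4a, C5 beside C4a is unsubstituted, and the C7 oxygen is meta to O1. A C2-symmetric, phloroglucinol-derived 2-silyl-1,3-bis(triflate) therefore gives the aryne and leaves a triflate on C5 beside the triple bond, which steers O to C8a and is excised afterwards.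
5. Ring order: rings A and B are bought as arenes → ring C of both units (step 8) → interflavan bond.

Key step: step 8

Assumption: the sense of induction of RuCl[TsDPEN](p-cymene) on ketone 20 is assigned by analogy with other α-aryl cyclic ketones ((S,S) complex → (2S,3S) alcohol); if it proves to be the reverse, the two antipodal complexes are exchanged between steps 11 and 13, since both product antipodes are used.

## Route

Step 1
Reactants: 1 3,4-bis(benzyloxy)benzaldehyde; 2 triethyl 2-ethoxyphosphonoacetate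
Product: 3 ethyl (Z)-3-[3,4-bis(benzyloxy)phenyl]-2-ethoxyprop-2-enoate
Conditions: NaH, THF, 0 °C to rt; chromatography
Reagents that add atoms: none
Why: Horner–Wadsworth–Emmons olefination of an aromatic aldehyde with a stabilised α-alkoxyphosphonate; the (Z)-isomer (aryl trans to the ester) is expected to predominate and is purified, and the alkene geometry is in any case lost at C2 in step 8.

Step 2
Reactants: 3 ethyl (Z)-3-[3,4-bis(benzyloxy)phenyl]-2-ethoxyprop-2-enoate
Product: 4 (Z)-3-[3,4-bis(benzyloxy)phenyl]-2-ethoxyprop-2-en-1-ol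
Conditions: i-Bu2AlH, CH2Cl2, −78 to 0 °C; aq. KNaC4H4O6 work-up
Reagents that add atoms: none
Why: 1,2-reduction of the conjugated ester to the allylic alcohol by two hydride transfers from the aluminium hydride; the enol ether and the benzyl ethers are inert.

Step 3
Reactants: 4 (Z)-3-[3,4-bis(benzyloxy)phenyl]-2-ethoxyprop-2-en-1-ol
Product: 5 (Z)-3-[3,4-bis(benzyloxy)phenyl]-2-ethoxyprop-2-enal
Conditions: activated MnO2, CH2Cl2, rt
Reagents that add atoms: none
Why: selective oxidation of an allylic alcohol with MnO2 under neutral conditions that spare the acid-labile enol ether.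

Step 4
Reactants: 6 phloroglucinol
Product: 7 5-(benzyloxy)benzene-1,3-diol
Conditions: BnBr (limiting), K2CO3, DMF, rt; excess 6 removed by aqueous wash
Reagents that add atoms: benzyl bromide, BrCc1ccccc1
Why: Williamson etherification; the triphenol is used in excess so that mono-O-benzylation should predominate statistically, and the water-soluble surplus is washed out.

Step 5
Reactants: 7 5-(benzyloxy)benzene-1,3-diol
Product: 8 5-(benzyloxy)-1,3-phenylene bis(N-isopropylcarbamate)
Conditions: i-PrNCO, Et3N (cat.), CH2Cl2, rt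
Reagents that add atoms: isopropyl isocyanate, CC(C)N=C=O
Why: base-catalysed addition of both phenols to the isocyanate gives the bis(carbamate), a strong directing group for ortho-metalation that can later be cleaved under mild conditions.

Step 6
Reactants: 8 5-(benzyloxy)-1,3-phenylene bis(N-isopropylcarbamate)
Product: 12 5-(benzyloxy)-2-(trimethylsilyl)-1,3-phenylene bis(N-isopropylcarbamate), via N-silyl carbamate 9 (not isolated), via aryllithium 10 (not isolated), via C-silyl intermediate 11 (not isolated)
Conditions: TBSOTf, TMEDA, Et2O, 0 °C to rt; n-BuLi, TMEDA, −78 °C; TMSCl, −78 °C to rt; aq. NaHSO4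
Reagents that add atoms: chlorotrimethylsilane, C[Si](C)(C)Cl
Why: directed ortho-metalation: after N-silylation of both carbamates, lithiation should occur at C2 between the two carbamate oxygens (doubly activated and preferred over the positions beside the weaker benzyloxy director), the aryllithium is silylated, and the N-silyl groups fall off on acidic work-up.

Step 7
Reactants: 12 5-(benzyloxy)-2-(trimethylsilyl)-1,3-phenylene bis(N-isopropylcarbamate)
Product: 14 5-(benzyloxy)-2-(trimethylsilyl)-1,3-phenylene bis(trifluoromethanesulfonate), via silylresorcinol 13 (not isolated)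
Conditions: DBU, Et2NH, MeCN, 40 °C; then PhNTf2, rt
Reagents that add atoms: N-phenylbis(trifluoromethanesulfonimide), O=S(=O)(N(c1ccccc1)S(=O)(=O)C(F)(F)F)C(F)(F)F
Why: E1cB cleavage of the N-isopropyl carbamates by DBU (diethylamine scavenges the isocyanate) releases the bis(phenoxide) of 13, which is triflated in the same flask to the o-silylaryl triflate.

Step 8
Reactants: 14 5-(benzyloxy)-2-(trimethylsilyl)-1,3-phenylene bis(trifluoromethanesulfonate); 5 (Z)-3-[3,4-bis(benzyloxy)phenyl]-2-ethoxyprop-2-enal
Product: 18 racemic 7-(benzyloxy)-2-[3,4-bis(benzyloxy)phenyl]-3-ethoxy-2H-chromen-5-yl trifluoromethanesulfonate, via aryne 15 (not isolated), via benzoxete 16 (not isolated), via o-quinone methide 17 (not isolated)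
Conditions: CsF, 5 in excess, MeCN–toluene, 25 to 60 °C, slow addition of 14
Reagents that add atoms: none
Why: Fluoride removes the silyl group of 14 and one of the two equivalent flanking triflates leaves, so the C2-symmetric precursor gives a single aryne 15 that keeps a triflyloxy group beside the triple bond; the carbonyl oxygen of 5 adds to the aryne carbon remote from that group and the aryl anion formed next to it closes on the carbonyl carbon, a stepwise (2+2) cycloaddition that gives the four-membered 2H-benzoxete 16. Ring 16 then opens by retro-4π electrocyclisation to o-quinone methide 17, whose thermal disrotatory oxa-6π electrocyclisation forms the O1–C2 bond and so expands the four-membered ring by the two enal carbons C3 and C2 to the 2H-pyran ring of 18. The closest known reaction type is the annulation of arynes with α,β-unsaturated aldehydes to 2H-chromenes, combined with the distal attack of nucleophiles on 3-(triflyloxy)arynes. The one new stereocentre, C2, is formed without control and 18 is racemic by design, because C2 becomes epimerisable in ketone 20 and is fixed only in steps 11 and 13. The step needs regioselectivity (O on C8a, C4 on C4a), which the inductive distortion of the aryne by the C5 triflate should secure against the weak opposing influence of the remote 7-benzyloxy group, and chemoselectivity for C=O over C=C, which rests on the push–pull deactivation of the enol-ether double bond of 5 and on fast four-membered collapse of the zwitterion before closure at the β-carbon or loss of triflate.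

Step 9
Reactants: 18 racemic 7-(benzyloxy)-2-[3,4-bis(benzyloxy)phenyl]-3-ethoxy-2H-chromen-5-yl trifluoromethanesulfonate
Product: 19 racemic 7-(benzyloxy)-2-[3,4-bis(benzyloxy)phenyl]-3-oxochroman-5-yl trifluoromethanesulfonate
Conditions: aq. HCl (1 M), THF, 0 °C to rt, under argon
Reagents that add atoms: water, O
Why: acid-catalysed enol-ether hydrolysis (protonation at C4, addition of water at C3, loss of ethanol) unmasks the flavan-3-one; the aryl triflate and benzyl ethers are stable to dilute aqueous acid.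

Step 10
Reactants: 19 racemic 7-(benzyloxy)-2-[3,4-bis(benzyloxy)phenyl]-3-oxochroman-5-yl trifluoromethanesulfonate
Product: 20 racemic 7-(benzyloxy)-2-[3,4-bis(benzyloxy)phenyl]chroman-3-one
Conditions: Pd(OAc)2 (cat.), dppf, HCO2H, Et3N, DMF, 60 °C, under argon
Reagents that add atoms: none
Why: palladium-catalysed reduction of the aryl triflate (oxidative addition of the C5–O bond to zerovalent palladium, formate exchange, decarboxylation, C–H reductive elimination) removes the directing group; the homogeneous phosphine complex should tolerate the benzyl ethers and the ketone.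

Step 11
Reactants: 20 racemic 7-(benzyloxy)-2-[3,4-bis(benzyloxy)phenyl]chroman-3-one
Product: 21 (2S,3S)-7-(benzyloxy)-2-[3,4-bis(benzyloxy)phenyl]chroman-3-ol (2,3-cis; tri-O-benzyl-ent-epifisetinidol)
Conditions: RuCl[(S,S)-TsDPEN](p-cymene) (cat.), HCO2H–Et3N (5:2), DMF, 40 °C
Reagents that add atoms: none
Why: Noyori–Ikariya asymmetric transfer hydrogenation with dynamic kinetic resolution: C2–H lies between the carbonyl, O1 and the aryl ring, so the enantiomers of 20 should interconvert through the enol faster than they are reduced, and the chiral ruthenium hydride reduces one of them with hydride delivery to C3 anti to the 2-aryl group, which sets C2 (S) and C3 (S) together as the 2,3-cis pair.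

Step 12
Reactants: 21 (2S,3S)-7-(benzyloxy)-2-[3,4-bis(benzyloxy)phenyl]chroman-3-ol
Product: 22 (2S,3S)-3,7-bis(benzyloxy)-2-[3,4-bis(benzyloxy)phenyl]chroman (tetra-O-benzyl-ent-epifisetinidol)
Conditions: NaH, BnBr, DMF, 0 °C to rt
Reagents that add atoms: benzyl bromide, BrCc1ccccc1
Why: Williamson benzylation of the secondary alkoxide; it masks the lower C3 hydroxyl so that only the upper C3 carbinol can be oxidised in step 18, and no stereocentre is involved.

Step 13
Reactants: 20 racemic 7-(benzyloxy)-2-[3,4-bis(benzyloxy)phenyl]chroman-3-one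
Product: 23 (2R,3R)-7-(benzyloxy)-2-[3,4-bis(benzyloxy)phenyl]chroman-3-ol (2,3-cis; tri-O-benzyl-epifisetinidol)
Conditions: RuCl[(R,R)-TsDPEN](p-cymene) (cat.), HCO2H–Et3N (5:2), DMF, 40 °C
Reagents that add atoms: none
Why: the same dynamic kinetic transfer hydrogenation with the antipodal catalyst should give the mirror-image 2,3-cis alcohol, with C2 (R) and C3 (R) set together from the same racemic ketone.

Step 14
Reactants: 23 (2R,3R)-7-(benzyloxy)-2-[3,4-bis(benzyloxy)phenyl]chroman-3-ol
Product: 25 (2R,3R,4S)-7-(benzyloxy)-2-[3,4-bis(benzyloxy)phenyl]-4-(2-ethoxyethoxy)chroman-3-ol (4β-ether; 3,4-trans), via C4 cation 24 (not isolated)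
Conditions: DDQ, 2-ethoxyethanol, CH2Cl2, rt
Reagents that add atoms: 2-ethoxyethanol, CCOCCO
Why: oxidative benzylic functionalisation of a protected flavan-3-ol: DDQ abstracts hydride from C4 (the cation is stabilised by the para 7-benzyloxy group and by O1), and the alcohol should add to cation 24 from the β-face, anti to the 2-aryl and 3-hydroxyl groups, giving the 3,4-trans ether.

Step 15
Reactants: 25 (2R,3R,4S)-7-(benzyloxy)-2-[3,4-bis(benzyloxy)phenyl]-4-(2-ethoxyethoxy)chroman-3-ol
Product: 26 (2R,3R,4S)-7-(benzyloxy)-2-[3,4-bis(benzyloxy)phenyl]-4-(2-ethoxyethoxy)chroman-3-yl acetate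
Conditions: Ac2O, pyridine, DMAP (cat.), CH2Cl2, 0 °C to rt
Reagents that add atoms: acetic anhydride, CC(=O)OC(C)=O
Why: DMAP-catalysed acylation of the secondary 3-hydroxyl under basic conditions that leave the acid-labile C4 ether untouched; the acetate keeps the hydroxyl from acting as a nucleophile in step 16 and adds a second α-face shield beside C4, and no stereocentre is involved.

Step 16
Reactants: 26 (2R,3R,4S)-7-(benzyloxy)-2-[3,4-bis(benzyloxy)phenyl]-4-(2-ethoxyethoxy)chroman-3-yl acetate; 22 (2S,3S)-3,7-bis(benzyloxy)-2-[3,4-bis(benzyloxy)phenyl]chroman (in excess)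
Product: 28 benzyl-protected 3-O-acetyl (4β→6) dimer (upper unit 2,3-cis-3,4-trans), via 3-acetoxy C4 cation 27 (not isolated)
Conditions: TMSOTf (substoichiometric), CH2Cl2, −78 to −40 °C; surplus 22 recovered
Reagents that add atoms: none
Why: Lewis-acid-promoted Friedel–Crafts alkylation: TMSOTf ionises the C4 ether to the 3-acetoxy cation 27, whose α-face is covered by the 2-aryl group and by the carbonyl oxygen of the 3α-acetate (anchimeric assistance), so C6' of 22 (para to O1', ortho to the 7'-benzyloxy group and less hindered than C8') should attack on the β-face and set C4 as 4β; the excess of 22 suppresses self-condensation.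

Step 17
Reactants: 28 benzyl-protected 3-O-acetyl (4β→6) dimer
Product: 29 benzyl-protected (4β→6) dimer (upper unit 2,3-cis-3,4-trans; free upper 3-OH)
Conditions: K2CO3, MeOH–THF, rt to 40 °C
Reagents that add atoms: none
Why: base-catalysed methanolysis (transesterification) of the only ester, with acyl–oxygen cleavage so that C3 keeps its configuration; the benzyl ethers and the interflavan bond are inert to mild base.

Step 18
Reactants: 29 benzyl-protected (4β→6) dimer
Product: 30 upper-unit 3-ketone of 29 (2α-aryl and 4β-aryl; 2,4-trans)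
Conditions: Dess–Martin periodinane, CH2Cl2, 0 °C to rt; aq. Na2S2O3/NaHCO3 work-up
Reagents that add atoms: none
Why: Dess–Martin oxidation of the only free hydroxyl under neutral conditions; C2 and C4 should keep their configuration because the 2,4-trans arrangement (2-aryl equatorial, 4-aryl pseudo-axial) is also the thermodynamically preferred one.

Step 19
Reactants: 30 upper-unit 3-ketone of 29
Product: 31 benzyl-protected derivative of the target (upper unit 2,3-trans-3,4-cis; free 3β-OH)
Conditions: NaBH4, CeCl3·7H2O, MeOH–THF, −78 to −40 °C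
Reagents that add atoms: none
Why: Luche reduction: hydride should attack the C3 carbonyl axially from the α-face, anti to the pseudo-axial 4β-aryl group, giving the equatorial 3β-alcohol (3S), trans to the 2-aryl and cis to the 4-aryl group; low temperature and the non-basic cerium medium guard against enolisation at C2 and C4.

Step 20
Reactants: 31 benzyl-protected derivative of the target
Product: 32 (2R,3S,4S)-2-(3,4-dihydroxyphenyl)-4-[(2S,3S)-2-(3,4-dihydroxyphenyl)-3,7-dihydroxychroman-6-yl]chroman-3,7-diol
Conditions: H2 (1 atm), Pd(OH)2/C, THF–MeOH–H2O, rt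
Reagents that add atoms: none
Why: hydrogenolysis of the seven benzyl ethers under neutral conditions; the interflavan bond and the benzylic C2–O1 bonds should survive mild hydrogenolysis, and no stereocentre is touched.

## Compound list

1 | 3,4-bis(benzyloxy)benzaldehyde | O=Cc1ccc(OCc2ccccc2)c(OCc2ccccc2)c1 | starting material
2 | triethyl 2-ethoxyphosphonoacetate (racemic) | CCOC(=O)C(OCC)P(=O)(OCC)OCC | starting material
3 | ethyl (Z)-3-[3,4-bis(benzyloxy)phenyl]-2-ethoxyprop-2-enoate | CCO/C(C(=O)OCC)=C\c1ccc(OCc2ccccc2)c(OCc2ccccc2)c1 | intermediate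
4 | (Z)-3-[3,4-bis(benzyloxy)phenyl]-2-ethoxyprop-2-en-1-ol | CCO/C(CO)=C\c1ccc(OCc2ccccc2)c(OCc2ccccc2)c1 | intermediate
5 | (Z)-3-[3,4-bis(benzyloxy)phenyl]-2-ethoxyprop-2-enal | CCO/C(C=O)=C\c1ccc(OCc2ccccc2)c(OCc2ccccc2)c1 | intermediate
6 | phloroglucinol | Oc1cc(O)cc(O)c1 | starting material
7 | 5-(benzyloxy)benzene-1,3-diol | Oc1cc(O)cc(OCc2ccccc2)c1 | intermediate
8 | 5-(benzyloxy)-1,3-phenylene bis(N-isopropylcarbamate) | CC(C)NC(=O)Oc1cc(OCc2ccccc2)cc(OC(=O)NC(C)C)c1 | intermediate
9 | N,N'-bis(tert-butyldimethylsilyl) derivative of 8 | CC(C)N(C(=O)Oc1cc(OCc2ccccc2)cc(OC(=O)N(C(C)C)[Si](C)(C)C(C)(C)C)c1)[Si](C)(C)C(C)(C)C | intermediate (not isolated)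
10 | 2-lithio derivative of 9 | [Li]c1c(OC(=O)N(C(C)C)[Si](C)(C)C(C)(C)C)cc(OCc2ccccc2)cc1OC(=O)N(C(C)C)[Si](C)(C)C(C)(C)C | intermediate (not isolated)
11 | 2-(trimethylsilyl) derivative of 9 | C[Si](C)(C)c1c(OC(=O)N(C(C)C)[Si](C)(C)C(C)(C)C)cc(OCc2ccccc2)cc1OC(=O)N(C(C)C)[Si](C)(C)C(C)(C)C | intermediate (not isolated)
12 | 5-(benzyloxy)-2-(trimethylsilyl)-1,3-phenylene bis(N-isopropylcarbamate) | C[Si](C)(C)c1c(OC(=O)NC(C)C)cc(OCc2ccccc2)cc1OC(=O)NC(C)C | intermediate
13 | 5-(benzyloxy)-2-(trimethylsilyl)benzene-1,3-diol (present as its bis(phenoxide)) | C[Si](C)(C)c1c(O)cc(OCc2ccccc2)cc1O | intermediate (not isolated)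
14 | 5-(benzyloxy)-2-(trimethylsilyl)-1,3-phenylene bis(trifluoromethanesulfonate) | C[Si](C)(C)c1c(OS(=O)(=O)C(F)(F)F)cc(OCc2ccccc2)cc1OS(=O)(=O)C(F)(F)F | intermediate
15 | 5-(benzyloxy)-3-(triflyloxy)benzyne | FC(F)(F)S(=O)(=O)OC1=CC(OCc2ccccc2)=CC#C1 | intermediate (not isolated)
16 | 5-(benzyloxy)-2-[(Z)-2-[3,4-bis(benzyloxy)phenyl]-1-ethoxyethenyl]-2H-1-benzoxet-3-yl triflate (racemic; O on the aryne carbon remote from the triflate) | CCO/C(=C\c1ccc(OCc2ccccc2)c(OCc2ccccc2)c1)C1Oc2cc(OCc3ccccc3)cc(OS(=O)(=O)C(F)(F)F)c21 | intermediate (not isolated)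
17 | o-quinone methide: 3-(benzyloxy)-6-[(Z)-3-[3,4-bis(benzyloxy)phenyl]-2-ethoxyprop-2-enylidene]-5-(triflyloxy)cyclohexa-2,4-dien-1-one, side chain cis to the ring carbonyl | CCO/C(=C\c1ccc(OCc2ccccc2)c(OCc2ccccc2)c1)/C=C1\C(=O)C=C(OCc2ccccc2)C=C1OS(=O)(=O)C(F)(F)F | intermediate (not isolated)
18 | 7-(benzyloxy)-2-[3,4-bis(benzyloxy)phenyl]-3-ethoxy-2H-chromen-5-yl trifluoromethanesulfonate (racemic) | CCOC1=Cc2c(OS(=O)(=O)C(F)(F)F)cc(OCc3ccccc3)cc2OC1c1ccc(OCc2ccccc2)c(OCc2ccccc2)c1 | intermediate
19 | 7-(benzyloxy)-2-[3,4-bis(benzyloxy)phenyl]-3-oxochroman-5-yl trifluoromethanesulfonate (racemic) | O=C1Cc2c(OS(=O)(=O)C(F)(F)F)cc(OCc3ccccc3)cc2OC1c1ccc(OCc2ccccc2)c(OCc2ccccc2)c1 | intermediate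
20 | 7-(benzyloxy)-2-[3,4-bis(benzyloxy)phenyl]chroman-3-one (racemic; C2 epimerisable) | O=C1Cc2ccc(OCc3ccccc3)cc2OC1c1ccc(OCc2ccccc2)c(OCc2ccccc2)c1 | intermediate
21 | (2S,3S)-7-(benzyloxy)-2-[3,4-bis(benzyloxy)phenyl]chroman-3-ol | C(c1ccccc1)Oc1ccc2c(c1)O[C@@H](c1ccc(OCc3ccccc3)c(OCc3ccccc3)c1)[C@@H](O)C2 | intermediate
22 | (2S,3S)-3,7-bis(benzyloxy)-2-[3,4-bis(benzyloxy)phenyl]chroman | C(c1ccccc1)Oc1ccc2c(c1)O[C@@H](c1ccc(OCc3ccccc3)c(OCc3ccccc3)c1)[C@@H](OCc1ccccc1)C2 | intermediate
23 | (2R,3R)-7-(benzyloxy)-2-[3,4-bis(benzyloxy)phenyl]chroman-3-ol | C(c1ccccc1)Oc1ccc2c(c1)O[C@H](c1ccc(OCc3ccccc3)c(OCc3ccccc3)c1)[C@H](O)C2 | intermediate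
24 | (2R,3R)-7-(benzyloxy)-2-[3,4-bis(benzyloxy)phenyl]-3-hydroxychroman-4-ylium | C(c1ccccc1)Oc1ccc2c(c1)O[C@H](c1ccc(OCc3ccccc3)c(OCc3ccccc3)c1)[C@H](O)[CH+]2 | intermediate (not isolated)
25 | (2R,3R,4S)-7-(benzyloxy)-2-[3,4-bis(benzyloxy)phenyl]-4-(2-ethoxyethoxy)chroman-3-ol (4β-ether) | C(c1ccccc1)Oc1ccc2c(c1)O[C@H](c1ccc(OCc3ccccc3)c(OCc3ccccc3)c1)[C@H](O)[C@H]2OCCOCC | intermediate
26 | (2R,3R,4S)-7-(benzyloxy)-2-[3,4-bis(benzyloxy)phenyl]-4-(2-ethoxyethoxy)chroman-3-yl acetate (4β-ether, 3α-acetate) | C(c1ccccc1)Oc1ccc2c(c1)O[C@H](c1ccc(OCc3ccccc3)c(OCc3ccccc3)c1)[C@H](OC(C)=O)[C@H]2OCCOCC | intermediate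
27 | (2R,3R)-3-acetoxy-7-(benzyloxy)-2-[3,4-bis(benzyloxy)phenyl]chroman-4-ylium | C(c1ccccc1)Oc1ccc2c(c1)O[C@H](c1ccc(OCc3ccccc3)c(OCc3ccccc3)c1)[C@H](OC(C)=O)[CH+]2 | intermediate (not isolated)
28 | benzyl-protected 3-O-acetyl (4β→6) dimer (upper unit: 2-aryl α, 3-OAc α, 4-aryl β) | C(c1ccccc1)Oc1ccc2c(c1)O[C@H](c1ccc(OCc3ccccc3)c(OCc3ccccc3)c1)[C@H](OC(C)=O)[C@H]2c1cc2c(cc1OCc1ccccc1)O[C@@H](c1ccc(OCc3ccccc3)c(OCc3ccccc3)c1)[C@@H](OCc1ccccc1)C2 | intermediate
29 | benzyl-protected (4β→6) dimer (upper unit: 2-aryl α, 3-OH α, 4-aryl β) | C(c1ccccc1)Oc1ccc2c(c1)O[C@H](c1ccc(OCc3ccccc3)c(OCc3ccccc3)c1)[C@H](O)[C@H]2c1cc2c(cc1OCc1ccccc1)O[C@@H](c1ccc(OCc3ccccc3)c(OCc3ccccc3)c1)[C@@H](OCc1ccccc1)C2 | intermediate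
30 | upper-unit 3-ketone of 29 (2-aryl α, 4-aryl β) | C(c1ccccc1)Oc1ccc2c(c1)O[C@H](c1ccc(OCc3ccccc3)c(OCc3ccccc3)c1)C(=O)[C@H]2c1cc2c(cc1OCc1ccccc1)O[C@@H](c1ccc(OCc3ccccc3)c(OCc3ccccc3)c1)[C@@H](OCc1ccccc1)C2 | intermediate
31 | benzyl-protected derivative of the target (upper unit: 2-aryl α, 3-OH β, 4-aryl β) | C(c1ccccc1)Oc1ccc2c(c1)O[C@H](c1ccc(OCc3ccccc3)c(OCc3ccccc3)c1)[C@@H](O)[C@H]2c1cc2c(cc1OCc1ccccc1)O[C@@H](c1ccc(OCc3ccccc3)c(OCc3ccccc3)c1)[C@@H](OCc1ccccc1)C2 | intermediate
32 | (2R,3S,4S)-2-(3,4-dihydroxyphenyl)-4-[(2S,3S)-2-(3,4-dihydroxyphenyl)-3,7-dihydroxychroman-6-yl]chroman-3,7-diol | Oc1ccc2c(c1)O[C@H](c1ccc(O)c(O)c1)[C@@H](O)[C@H]2c1cc2c(cc1O)O[C@@H](c1ccc(O)c(O)c1)[C@@H](O)C2 | target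

## Step count and risks

Total step count: 20. Longest linear sequence: 15 steps (steps 4–10, then 13–20).

Steps most likely to fail:

1. Step 8 (aryne annulation). The aryne or the zwitterion may be diverted: addition across the electron-rich enol-ether C=C of 5, closure at the β-carbon instead of the carbonyl carbon, or loss of triflate from the aryl anion next to it. The fallback sets out from 1 and 14 and returns at 19. Wittig reaction of 1 with Ph3P=CHCHO (toluene, 80 °C) should give the parent (E)-3-[3,4-bis(benzyloxy)phenyl]prop-2-enal F1, the enal type for which this annulation is established. The same CsF-mediated reaction with 14 should then give 7-(benzyloxy)-2-[3,4-bis(benzyloxy)phenyl]-2H-chromen-5-yl triflate F2, still by benzoxete ring expansion. Hydroboration–oxidation (BH3·SMe2, THF; NaBO3·4H2O), with boron adding to C3 anti to the 2-aryl group, should give racemic 2,3-trans-7-(benzyloxy)-2-[3,4-bis(benzyloxy)phenyl]-3-hydroxychroman-5-yl triflate F3. Dess–Martin oxidation of F3 gives 19. The C3 oxygen is thus introduced after, not during, the ring-forming event.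

2. Step 11 (and its mirror image, step 13). Epimerisation at C2 may be too slow relative to reduction, or the catalyst may discriminate weakly between the ketone enantiomers and faces, which would erode enantiomeric and cis/trans purity. The fallback sets out from 20 and returns at 21 and 23. Substrate-controlled reduction with LiBH(s-Bu)3 (THF, −78 °C; hydride anti to the 2-aryl group) should give the racemic 2,3-cis alcohol, an equimolar mixture of 21 and 23. The antipodes are then separated by preparative chromatography on a chiral stationary phase. Nothing is wasted, because 21 feeds step 12 and 23 feeds step 14. This fallback makes no compound outside the list (entry F0).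

3. Step 16 (interflavan bond). The electrophile may self-condense through its own ring A, some attack may occur at C8', and the new bond may be cleaved again by acid. The fallback sets out from 26 and returns at 28. Compound 26 is first converted with benzyl mercaptan and a little TMSOTf (CH2Cl2, −40 °C; the thiol in excess outcompetes all carbon nucleophiles) into the bench-stable 3-O-acetyl-4β-(benzylsulfanyl)-7,3',4'-tri-O-benzyl-epifisetinidol F4 (2,3-cis-3,4-trans). F4 is then activated thiophilically with AgBF4 in THF at 0 °C in the presence of 22, so that the carbon–carbon bond forms without a silyl Lewis acid and with the same β-face approach.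

## Further compounds

F1 | step 8 | (E)-3-[3,4-bis(benzyloxy)phenyl]prop-2-enal | O=C/C=C/c1ccc(OCc2ccccc2)c(OCc2ccccc2)c1
F2 | step 8 | 7-(benzyloxy)-2-[3,4-bis(benzyloxy)phenyl]-2H-chromen-5-yl trifluoromethanesulfonate (racemic) | C1=Cc2c(OS(=O)(=O)C(F)(F)F)cc(OCc3ccccc3)cc2OC1c1ccc(OCc2ccccc2)c(OCc2ccccc2)c1
F3 | step 8 | racemic 2,3-trans-7-(benzyloxy)-2-[3,4-bis(benzyloxy)phenyl]-3-hydroxychroman-5-yl trifluoromethanesulfonate (one enantiomer drawn) | C(c1ccccc1)Oc1cc(OS(=O)(=O)C(F)(F)F)c2c(c1)O[C@H](c1ccc(OCc3ccccc3)c(OCc3ccccc3)c1)[C@@H](O)C2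
F0 | step 11 | none | none
F4 | step 16 | 3-O-acetyl-4β-(benzylsulfanyl)-7,3',4'-tri-O-benzyl-epifisetinidol (2-aryl α, 3-OAc α, 4-S β) | C(c1ccccc1)Oc1ccc2c(c1)O[C@H](c1ccc(OCc3ccccc3)c(OCc3ccccc3)c1)[C@H](OC(C)=O)[C@H]2SCc1ccccc1
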